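**Retrosynthetic overview**
1. Target 28 ← desilylation ← acylation of the only secondary OH ← γ-lactone closed last by Pd-catalysed cyclocarbonylation of a cis-2-ethynylcycloheptanol (22).
2. 22 ← hydroxyl-directed reduction of 2-acyl-2-hydroxycycloheptanone 20 ← one-carbon ring expansion (α-ketol 1,2-shift, six → seven) of the cyclohexanol-derived β-hydroxy-α-diketone 19, which relays the carbinol configuration to the quaternary C–OH centre.
3. 19 ← oxygen transfer to the aldol adduct 18 of diazoketone 17 (from (S)-3-hydroxybutanoic acid) and cyclohexanone 12.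
4. 12 ← 2-methylcyclohex-2-en-1-one by asymmetric β-borylation/oxidation, dehydrogenation, conjugate alkynylation/bromination and formate inversion.
5. Ring order: cyclohexane (bought) → cycloheptane (ring expansion) → lactone (carbonylation).

Assumption: (R)-2-methylbutanoic acid and (S)-3-hydroxybutanoic acid are bought enantiopure, and the Josiphos enantiomer in step 1 is the one that gives the (3R)-boronate (its mirror image is used if the sense is opposite).

**Step 1**
Reactants: 1 2-methylcyclohex-2-en-1-one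
Product: 3 (2S,3R)-3-hydroxy-2-methylcyclohexan-1-one, via boronate ester 2 (not isolated)
Conditions: B2pin2, CuCl (3 mol%), NaOtBu (5 mol%), (R,Sp)-Josiphos (3 mol%), MeOH (2 equiv), THF, rt; then NaBO3·4H2O, THF/H2O, rt
Reagents that add atoms: sodium perborate, [Na+].[O-]OB=O
Why: Copper-catalysed asymmetric conjugate borylation sets C3 under ligand control, C–B oxidation goes with retention, and the enolisable C2 centre settles to the trans (diequatorial) isomer in the basic perborate medium.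

**Step 2**
Reactants: 3 (2S,3R)-3-hydroxy-2-methylcyclohexan-1-one
Product: 4 (2S,3R)-3-[(tert-butyldimethylsilyl)oxy]-2-methylcyclohexan-1-one
Conditions: TBSCl, imidazole, DMF, rt
Reagents that add atoms: tert-butyldimethylsilyl chloride, CC(C)(C)[Si](C)(C)Cl
Why: Routine silylation blocks retro-aldol and elimination of the β-hydroxy ketone and leaves both stereocentres untouched.

**Step 3**
Reactants: 4 (2S,3R)-3-[(tert-butyldimethylsilyl)oxy]-2-methylcyclohexan-1-one
Product: 6 (5R,6S)-5-[(tert-butyldimethylsilyl)oxy]-6-methylcyclohex-2-en-1-one, via silyl enol ether 5 (not isolated)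
Conditions: LiN(iPr)2, THF, −78 °C; TMSCl; then Pd(OAc)2 (1.05 equiv), MeCN, rt
Reagents that add atoms: none
Why: Kinetic deprotonation takes place at the unsubstituted C6 methylene, and Saegusa–Ito dehydrogenation of the silyl enol ether gives the enone without touching the stereocentres.

**Step 4**
Reactants: 6 (5R,6S)-5-[(tert-butyldimethylsilyl)oxy]-6-methylcyclohex-2-en-1-one; 7 ethynyltrimethylsilane
Product: 9 (2S,3S,5R,6S)-2-bromo-5-[(tert-butyldimethylsilyl)oxy]-6-methyl-3-[(trimethylsilyl)ethynyl]cyclohexan-1-one, via silyl enol ether 8 (not isolated)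
Conditions: 7, n-BuLi, THF, −78 °C; ZnBr2; then 6, TMSOTf, Et2O/THF, −40 °C; then NBS, THF, −78 °C
Reagents that add atoms: N-bromosuccinimide, O=C1CCC(=O)N1Br
Why: Silyl-triflate-promoted conjugate addition of the alkynylzinc enters axially anti to the C5 silyloxy group (3,5-trans) and gives a regiodefined silyl enol ether, which NBS brominates anti to the new pseudoaxial alkynyl group (2,3-trans).

**Step 5**
Reactants: 9 (2S,3S,5R,6S)-2-bromo-5-[(tert-butyldimethylsilyl)oxy]-6-methyl-3-[(trimethylsilyl)ethynyl]cyclohexan-1-one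
Product: 11 (2R,3S,5R,6S)-5-[(tert-butyldimethylsilyl)oxy]-3-ethynyl-2-hydroxy-6-methylcyclohexan-1-one, via formate ester 10 (not isolated)
Conditions: HCO2K, 18-crown-6 (cat.), DMF, 0 °C to rt; then K2CO3 (0.3 equiv), MeOH, 0 °C
Reagents that add atoms: potassium formate, [K+].[O-]C=O
Why: SN2 displacement of the activated α-bromo ketone by formate inverts C2 so that oxygen ends equatorial and cis to the alkynyl group, and mild methanolysis then removes the formyl group and the alkynyl silane together.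

**Step 6**
Reactants: 11 (2R,3S,5R,6S)-5-[(tert-butyldimethylsilyl)oxy]-3-ethynyl-2-hydroxy-6-methylcyclohexan-1-one
Product: 12 (2R,3S,5R,6S)-5-[(tert-butyldimethylsilyl)oxy]-3-ethynyl-6-methyl-2-[(triethylsilyl)oxy]cyclohexan-1-one
Conditions: TESCl, imidazole, DMF, 0 °C
Reagents that add atoms: chlorotriethylsilane, CC[Si](Cl)(CC)CC
Why: The secondary α-hydroxyl is capped with a silyl group that can later be removed selectively beside the two TBS ethers.

**Step 7**
Reactants: 13 (S)-3-hydroxybutanoic acid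
Product: 14 tert-butyldimethylsilyl (S)-3-[(tert-butyldimethylsilyl)oxy]butanoate
Conditions: TBSCl (2.3 equiv), imidazole, DMF, rt
Reagents that add atoms: tert-butyldimethylsilyl chloride, CC(C)(C)[Si](C)(C)Cl
Why: Bis-silylation protects the alcohol and turns the acid into a silyl ester that converts directly into the acid chloride, with the stereocentre untouched.

**Step 8**
Reactants: 14 tert-butyldimethylsilyl (S)-3-[(tert-butyldimethylsilyl)oxy]butanoate; 15 (trimethylsilyl)diazomethane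
Product: 17 (S)-4-[(tert-butyldimethylsilyl)oxy]-1-diazopentan-2-one, via acid chloride 16 (not isolated)
Conditions: (COCl)2, DMF (cat.), CH2Cl2, 0 °C to rt; evaporate; then 15, MeCN/THF, 0 °C
Reagents that add atoms: none
Why: Silyl esters give acid chlorides with oxalyl chloride under neutral conditions, and C-acylation of the silyl diazomethane with loss of TMSCl (Arndt–Eistert-type diazoketone synthesis) gives the diazoketone.

**Step 9**
Reactants: 12 (2R,3S,5R,6S)-5-[(tert-butyldimethylsilyl)oxy]-3-ethynyl-6-methyl-2-[(triethylsilyl)oxy]cyclohexan-1-one; 17 (S)-4-[(tert-butyldimethylsilyl)oxy]-1-diazopentan-2-one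
Product: 18 (4S)-4-[(tert-butyldimethylsilyl)oxy]-1-[(1R,2R,3S,5R,6S)-5-[(tert-butyldimethylsilyl)oxy]-3-ethynyl-1-hydroxy-6-methyl-2-[(triethylsilyl)oxy]cyclohexyl]-1-diazopentan-2-one
Conditions: 17 (1.2 equiv), LiN(iPr)2 (1.15 equiv), THF, −78 °C; then 12, −78 °C, 30 min; AcOH quench at −78 °C
Reagents that add atoms: none
Why: Aldol-type addition of the lithiated diazoketone takes the equatorial trajectory, anti to the axial 3-ethynyl group, so the new C–C bond is trans to the ethynyl group and the tertiary hydroxyl is axial and cis to the OTES group.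

**Step 10**
Reactants: 18 (4S)-4-[(tert-butyldimethylsilyl)oxy]-1-[(1R,2R,3S,5R,6S)-5-[(tert-butyldimethylsilyl)oxy]-3-ethynyl-1-hydroxy-6-methyl-2-[(triethylsilyl)oxy]cyclohexyl]-1-diazopentan-2-one
Product: 20 (2R,3S,4R,6S,7R)-4-[(tert-butyldimethylsilyl)oxy]-2-[(3S)-3-[(tert-butyldimethylsilyl)oxy]butanoyl]-6-ethynyl-2-hydroxy-3-methyl-7-[(triethylsilyl)oxy]cycloheptan-1-one, via diketone 19 (not isolated)
Conditions: DMDO (1.1 equiv), acetone, −78 to 0 °C; evaporate; then Me2AlCl (1.2 equiv), CH2Cl2, −78 to −20 °C; aq. KNaC4H4O6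
Reagents that add atoms: dimethyldioxirane, CC1(C)OO1
Why: Proposed new method: aluminium-templated α-ketol ring expansion of a cyclohexanol-derived β-hydroxy-α-diketone, in which Me2AlCl turns the tertiary alcohol of 19 into a chloro(methyl)aluminium alkoxide that chelates the adjacent carbonyl in a five-membered ring (O–C–C=O syn) so that the C1–C6 ring bond (the methyl-bearing carbon, a better σ-donor and less encumbered than the silyloxy-bearing C2) shifts to the activated carbonyl carbon on the face fixed by the chelate, which relays the carbinol configuration to the new quaternary carbinol with retention at the migrating carbon and turns the six-membered ring into the seven-membered one; the shift is driven by conversion of the vicinal dione into a 1,3-dione whose central alkoxide is held on aluminium by both carbonyls; the closest known reaction type is the Lewis-acid-promoted α-ketol (acyloin) rearrangement of β-hydroxy-α-ketoesters and of 17-hydroxy-20-ketosteroids (D-homoannulation).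

**Step 11**
Reactants: 20 (2R,3S,4R,6S,7R)-4-[(tert-butyldimethylsilyl)oxy]-2-[(3S)-3-[(tert-butyldimethylsilyl)oxy]butanoyl]-6-ethynyl-2-hydroxy-3-methyl-7-[(triethylsilyl)oxy]cycloheptan-1-one
Product: 22 (3S)-3-[(tert-butyldimethylsilyl)oxy]-1-[(1S,2S,3R,4S,6R,7S)-6-[(tert-butyldimethylsilyl)oxy]-4-ethynyl-1,2,3-trihydroxy-7-methylcycloheptyl]butan-1-one, via hydroxy ketone 21 (not isolated)
Conditions: HF·pyridine, pyridine, THF, 0 °C; concentrate; then Me4NBH(OAc)3, MeCN/AcOH (1:1), −30 °C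
Reagents that add atoms: none
Why: The TES ether is cleaved selectively, and the freed secondary C7 hydroxyl binds the triacetoxyborohydride and delivers hydride only to the adjacent ring ketone from its own face (Saksena–Evans directed reduction, anti 1,2-diol), while the side-chain ketone has no secondary hydroxyl within reach.

**Step 12**
Reactants: 22 (3S)-3-[(tert-butyldimethylsilyl)oxy]-1-[(1S,2S,3R,4S,6R,7S)-6-[(tert-butyldimethylsilyl)oxy]-4-ethynyl-1,2,3-trihydroxy-7-methylcycloheptyl]butan-1-one; 23 carbon monoxide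
Product: 24 (3aS,5R,6S,7S,8S,8aR)-5-[(tert-butyldimethylsilyl)oxy]-7-[(3S)-3-[(tert-butyldimethylsilyl)oxy]butanoyl]-7,8-dihydroxy-6-methyl-3-methylideneoctahydro-2H-cyclohepta[b]furan-2-one
Conditions: PdCl2 (5 mol%), SnCl2 (5 mol%), PPh3 (10 mol%), CO (7 atm), MeCN, 75 °C
Reagents that add atoms: none
Why: Palladium-catalysed cyclocarbonylation of a homopropargylic alcohol (alkoxycarbonyl–palladium addition across the alkyne, then protonolysis) closes the α-methylene-γ-butyrolactone on the hydroxyl that gives the five-membered ring, and the cis fusion is already fixed by the cis C3-OH/C4-ethynyl relationship.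

**Step 13**
Reactants: 24 (3aS,5R,6S,7S,8S,8aR)-5-[(tert-butyldimethylsilyl)oxy]-7-[(3S)-3-[(tert-butyldimethylsilyl)oxy]butanoyl]-7,8-dihydroxy-6-methyl-3-methylideneoctahydro-2H-cyclohepta[b]furan-2-one; 25 (R)-2-methylbutanoic acid
Product: 27 (3aS,5R,6S,7S,8S,8aR)-5-[(tert-butyldimethylsilyl)oxy]-7-[(3S)-3-[(tert-butyldimethylsilyl)oxy]butanoyl]-7-hydroxy-6-methyl-3-methylidene-2-oxooctahydro-2H-cyclohepta[b]furan-8-yl (2R)-2-methylbutanoate, via mixed anhydride 26 (not isolated)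
Conditions: 25, 2,4,6-trichlorobenzoyl chloride, Et3N, THF, rt; then 24, DMAP, toluene, rt
Reagents that add atoms: none
Why: Yamaguchi esterification acylates the only secondary hydroxyl (the other free hydroxyl is tertiary) without epimerising the α-stereocentre of the acid.

**Step 14**
Reactants: 27 (3aS,5R,6S,7S,8S,8aR)-5-[(tert-butyldimethylsilyl)oxy]-7-[(3S)-3-[(tert-butyldimethylsilyl)oxy]butanoyl]-7-hydroxy-6-methyl-3-methylidene-2-oxooctahydro-2H-cyclohepta[b]furan-8-yl (2R)-2-methylbutanoate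
Product: 28 (3aS,5R,6S,7S,8S,8aR)-5,7-dihydroxy-7-[(3S)-3-hydroxybutanoyl]-6-methyl-3-methylidene-2-oxooctahydro-2H-cyclohepta[b]furan-8-yl (2R)-2-methylbutanoate
Conditions: HF·pyridine, THF/pyridine, 0 °C to rt
Reagents that add atoms: none
Why: Acidic fluoride removes both TBS ethers without base, which spares the α-ketol, the β-hydroxy ketone, the ester and the α-methylene lactone.

**Compound list**
1 | 2-methylcyclohex-2-en-1-one | CC1=CCCCC1=O | starting material
2 | (3R)-2-methyl-3-(4,4,5,5-tetramethyl-1,3,2-dioxaborolan-2-yl)cyclohexan-1-one (C2 epimers) | O=C1CCC[C@@H](B2OC(C)(C)C(C)(C)O2)C1C | intermediate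
3 | (2S,3R)-3-hydroxy-2-methylcyclohexan-1-one | O=C1CCC[C@@H](O)[C@@H]1C | intermediate
4 | (2S,3R)-3-[(tert-butyldimethylsilyl)oxy]-2-methylcyclohexan-1-one | O=C1CCC[C@@H](O[Si](C)(C)C(C)(C)C)[C@@H]1C | intermediate
5 | tert-butyldimethyl{[(1R,2S)-2-methyl-3-[(trimethylsilyl)oxy]cyclohex-3-en-1-yl]oxy}silane | C[Si](C)(C)OC1=CCC[C@@H](O[Si](C)(C)C(C)(C)C)[C@@H]1C | intermediate
6 | (5R,6S)-5-[(tert-butyldimethylsilyl)oxy]-6-methylcyclohex-2-en-1-one | O=C1C=CC[C@@H](O[Si](C)(C)C(C)(C)C)[C@@H]1C | intermediate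
7 | ethynyltrimethylsilane | C#C[Si](C)(C)C | starting material
8 | tert-butyldimethyl{[(1R,2S,5R)-2-methyl-3-[(trimethylsilyl)oxy]-5-[(trimethylsilyl)ethynyl]cyclohex-3-en-1-yl]oxy}silane | C[Si](C)(C)OC1=C[C@H](C#C[Si](C)(C)C)C[C@@H](O[Si](C)(C)C(C)(C)C)[C@@H]1C | intermediate
9 | (2S,3S,5R,6S)-2-bromo-5-[(tert-butyldimethylsilyl)oxy]-6-methyl-3-[(trimethylsilyl)ethynyl]cyclohexan-1-one | Br[C@H]1[C@H](C#C[Si](C)(C)C)C[C@@H](O[Si](C)(C)C(C)(C)C)[C@H](C)C1=O | intermediate
10 | (1R,3S,4R,6S)-4-[(tert-butyldimethylsilyl)oxy]-3-methyl-2-oxo-6-[(trimethylsilyl)ethynyl]cyclohexyl formate | O=CO[C@@H]1[C@H](C#C[Si](C)(C)C)C[C@@H](O[Si](C)(C)C(C)(C)C)[C@H](C)C1=O | intermediate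
11 | (2R,3S,5R,6S)-5-[(tert-butyldimethylsilyl)oxy]-3-ethynyl-2-hydroxy-6-methylcyclohexan-1-one | O[C@@H]1[C@H](C#C)C[C@@H](O[Si](C)(C)C(C)(C)C)[C@H](C)C1=O | intermediate
12 | (2R,3S,5R,6S)-5-[(tert-butyldimethylsilyl)oxy]-3-ethynyl-6-methyl-2-[(triethylsilyl)oxy]cyclohexan-1-one | CC[Si](CC)(CC)O[C@@H]1[C@H](C#C)C[C@@H](O[Si](C)(C)C(C)(C)C)[C@H](C)C1=O | intermediate
13 | (S)-3-hydroxybutanoic acid | C[C@H](O)CC(=O)O | starting material
14 | tert-butyldimethylsilyl (S)-3-[(tert-butyldimethylsilyl)oxy]butanoate | C[C@H](O[Si](C)(C)C(C)(C)C)CC(=O)O[Si](C)(C)C(C)(C)C | intermediate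
15 | (trimethylsilyl)diazomethane | C[Si](C)(C)C=[N+]=[N-] | starting material
16 | (S)-3-[(tert-butyldimethylsilyl)oxy]butanoyl chloride | C[C@H](O[Si](C)(C)C(C)(C)C)CC(=O)Cl | intermediate
17 | (S)-4-[(tert-butyldimethylsilyl)oxy]-1-diazopentan-2-one | C[C@H](O[Si](C)(C)C(C)(C)C)CC(=O)C=[N+]=[N-] | intermediate
18 | (4S)-4-[(tert-butyldimethylsilyl)oxy]-1-[(1R,2R,3S,5R,6S)-5-[(tert-butyldimethylsilyl)oxy]-3-ethynyl-1-hydroxy-6-methyl-2-[(triethylsilyl)oxy]cyclohexyl]-1-diazopentan-2-one | CC[Si](CC)(CC)O[C@@H]1[C@H](C#C)C[C@@H](O[Si](C)(C)C(C)(C)C)[C@H](C)[C@@]1(O)C(=[N+]=[N-])C(=O)C[C@H](C)O[Si](C)(C)C(C)(C)C | intermediate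
19 | (5S)-5-[(tert-butyldimethylsilyl)oxy]-1-[(1S,2R,3S,5R,6S)-5-[(tert-butyldimethylsilyl)oxy]-3-ethynyl-1-hydroxy-6-methyl-2-[(triethylsilyl)oxy]cyclohexyl]hexane-1,2-dione | CC[Si](CC)(CC)O[C@@H]1[C@H](C#C)C[C@@H](O[Si](C)(C)C(C)(C)C)[C@H](C)[C@@]1(O)C(=O)C(=O)C[C@H](C)O[Si](C)(C)C(C)(C)C | intermediate
20 | (2R,3S,4R,6S,7R)-4-[(tert-butyldimethylsilyl)oxy]-2-[(3S)-3-[(tert-butyldimethylsilyl)oxy]butanoyl]-6-ethynyl-2-hydroxy-3-methyl-7-[(triethylsilyl)oxy]cycloheptan-1-one | CC[Si](CC)(CC)O[C@@H]1[C@H](C#C)C[C@@H](O[Si](C)(C)C(C)(C)C)[C@H](C)[C@@](O)(C(=O)C[C@H](C)O[Si](C)(C)C(C)(C)C)C1=O | intermediate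
21 | (2R,3S,4R,6S,7R)-4-[(tert-butyldimethylsilyl)oxy]-2-[(3S)-3-[(tert-butyldimethylsilyl)oxy]butanoyl]-6-ethynyl-2,7-dihydroxy-3-methylcycloheptan-1-one | O[C@@H]1[C@H](C#C)C[C@@H](O[Si](C)(C)C(C)(C)C)[C@H](C)[C@@](O)(C(=O)C[C@H](C)O[Si](C)(C)C(C)(C)C)C1=O | intermediate
22 | (3S)-3-[(tert-butyldimethylsilyl)oxy]-1-[(1S,2S,3R,4S,6R,7S)-6-[(tert-butyldimethylsilyl)oxy]-4-ethynyl-1,2,3-trihydroxy-7-methylcycloheptyl]butan-1-one | O[C@@H]1[C@H](C#C)C[C@@H](O[Si](C)(C)C(C)(C)C)[C@H](C)[C@@](O)(C(=O)C[C@H](C)O[Si](C)(C)C(C)(C)C)[C@H]1O | intermediate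
23 | carbon monoxide | [C-]#[O+] | starting material
24 | (3aS,5R,6S,7S,8S,8aR)-5-[(tert-butyldimethylsilyl)oxy]-7-[(3S)-3-[(tert-butyldimethylsilyl)oxy]butanoyl]-7,8-dihydroxy-6-methyl-3-methylideneoctahydro-2H-cyclohepta[b]furan-2-one | C=C1C(=O)O[C@@H]2[C@H]1C[C@@H](O[Si](C)(C)C(C)(C)C)[C@H](C)[C@@](O)(C(=O)C[C@H](C)O[Si](C)(C)C(C)(C)C)[C@H]2O | intermediate
25 | (R)-2-methylbutanoic acid | CC[C@@H](C)C(=O)O | starting material
26 | (R)-2-methylbutanoic 2,4,6-trichlorobenzoic anhydride | CC[C@@H](C)C(=O)OC(=O)c1c(Cl)cc(Cl)cc1Cl | intermediate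
27 | (3aS,5R,6S,7S,8S,8aR)-5-[(tert-butyldimethylsilyl)oxy]-7-[(3S)-3-[(tert-butyldimethylsilyl)oxy]butanoyl]-7-hydroxy-6-methyl-3-methylidene-2-oxooctahydro-2H-cyclohepta[b]furan-8-yl (2R)-2-methylbutanoate | C=C1C(=O)O[C@@H]2[C@H]1C[C@@H](O[Si](C)(C)C(C)(C)C)[C@H](C)[C@@](O)(C(=O)C[C@H](C)O[Si](C)(C)C(C)(C)C)[C@H]2OC(=O)[C@H](C)CC | intermediate
28 | (3aS,5R,6S,7S,8S,8aR)-5,7-dihydroxy-7-[(3S)-3-hydroxybutanoyl]-6-methyl-3-methylidene-2-oxooctahydro-2H-cyclohepta[b]furan-8-yl (2R)-2-methylbutanoate (CNP0291806.3) | C=C1C(=O)O[C@@H]2[C@H]1C[C@@H](O)[C@H](C)[C@@](O)(C(=O)C[C@H](C)O)[C@H]2OC(=O)[C@H](C)CC | target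

**Totals:** 14 steps; longest linear sequence 12 (steps 1–6 and 9–14).

**Steps most likely to fail**

Step 10 (the proposed ring expansion). The silyloxy-bearing ring carbon may migrate instead, the wrong rotamer may react, or the equilibrium may not favour the seven-membered ring.

Step 12 (cyclocarbonylation on a polyfunctional triol). The α-ketol may not survive 75 °C with SnCl2, or the catalyst may stall. Fallback setting out from 22: Markovnikov hydrosilylation with [Cp*Ru(MeCN)3]PF6 (cat.) and Et3SiH in CH2Cl2 gives the vinylsilane (3S)-3-[(tert-butyldimethylsilyl)oxy]-1-[(1S,2S,3R,4R,6R,7S)-6-[(tert-butyldimethylsilyl)oxy]-1,2,3-trihydroxy-7-methyl-4-[1-(triethylsilyl)ethenyl]cycloheptyl]butan-1-one F1. Iododesilylation with NIS in (CF3)2CHOH at 0 °C gives the vinyl iodide (3S)-3-[(tert-butyldimethylsilyl)oxy]-1-[(1S,2S,3R,4R,6R,7S)-6-[(tert-butyldimethylsilyl)oxy]-1,2,3-trihydroxy-4-(1-iodoethenyl)-7-methylcycloheptyl]butan-1-one F2. Carbonylative lactonisation with Pd(PPh3)4 (cat.), CO (1 atm) and Et3N in THF at 50 °C returns to the route at 24.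

Step 5 (SN2 on a hindered α-bromo ketone). Elimination or epimerisation may compete. Fallback setting out from 6: the conjugate alkynylation of step 4 is run to silyl enol ether 8, which is oxidised with DMDO (Rubottom oxidation, acetone, −78 °C, then citric acid/MeOH). The oxidant enters anti to the alkynyl group and gives the trans α-hydroxy ketone (2S,3S,5R,6S)-5-[(tert-butyldimethylsilyl)oxy]-2-hydroxy-6-methyl-3-[(trimethylsilyl)ethynyl]cyclohexan-1-one F3. Mitsunobu inversion with formic acid (PPh3, DIAD, THF, 0 °C) gives formate 10, and K2CO3/MeOH as in step 5 returns to the route at 11.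

**Further compounds**
F1 | step 12 | (3S)-3-[(tert-butyldimethylsilyl)oxy]-1-[(1S,2S,3R,4R,6R,7S)-6-[(tert-butyldimethylsilyl)oxy]-1,2,3-trihydroxy-7-methyl-4-[1-(triethylsilyl)ethenyl]cycloheptyl]butan-1-one | O[C@@H]1[C@H](C(=C)[Si](CC)(CC)CC)C[C@@H](O[Si](C)(C)C(C)(C)C)[C@H](C)[C@@](O)(C(=O)C[C@H](C)O[Si](C)(C)C(C)(C)C)[C@H]1O
F2 | step 12 | (3S)-3-[(tert-butyldimethylsilyl)oxy]-1-[(1S,2S,3R,4R,6R,7S)-6-[(tert-butyldimethylsilyl)oxy]-1,2,3-trihydroxy-4-(1-iodoethenyl)-7-methylcycloheptyl]butan-1-one | O[C@@H]1[C@H](C(I)=C)C[C@@H](O[Si](C)(C)C(C)(C)C)[C@H](C)[C@@](O)(C(=O)C[C@H](C)O[Si](C)(C)C(C)(C)C)[C@H]1O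
F3 | step 5 | (2S,3S,5R,6S)-5-[(tert-butyldimethylsilyl)oxy]-2-hydroxy-6-methyl-3-[(trimethylsilyl)ethynyl]cyclohexan-1-one | O[C@H]1[C@H](C#C[Si](C)(C)C)C[C@@H](O[Si](C)(C)C(C)(C)C)[C@H](C)C1=O
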